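**Plan**

1. Retrosynthesis: remove the eight O-benzyl groups; cut the C2–aryl bond of the upper unit (ring B leaves as an aryl nucleophile, C2 becomes an acetal carbon); cut ring C across O1–C2 and C3–C4 by a retro-[4+2] to an ortho-quinone methide and a chiral vinyl ether; cut the C4–C8 interflavan bond (aryllithium + aldehyde).
2. Enabling feature: O1 and C4 of ring C hang from the neighbouring ring-A carbons C8a and C4a, and C4 is the doubly benzylic carbon that also carries C8 of ring D, so ring C is the cycloadduct of the oxa-diene O1=C8a–C4a=C4 with a two-carbon C2–C3 ene.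
3. Forward: (+)-gallocatechin is benzylated and brominated at C8; in one flask its C8-lithium reagent adds to an O-Boc salicylaldehyde, the Boc group migrates and leaves, and the released quinone methide is trapped by the vinyl ether, which closes ring C as the last ring; C2 arylation then brings in ring B and hydrogenolysis frees the phenols.
4. Stereochemistry: C2/C3 of ring F come with (+)-gallocatechin; C4 (R) comes from the (1S,2R)-2-phenylcyclohexyl auxiliary on the vinyl ether in an endo cycloaddition; C2 (S) comes from 1,3-induction, the aryl group adding to the ring-C oxocarbenium ion anti to the C4 aryl group (2,4-trans).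

Key step: step 6

Remark: (+)-gallocatechin (2R,3S), (1S,2R)-trans-2-phenylcyclohexanol and potassium [4-(benzyloxy)phenyl]trifluoroborate are taken as purchasable; the upper unit of the target is read as (2S,4R), i.e. 2,4-trans.

Ring letters: upper flavan unit A (resorcinol ring), B (4-hydroxyphenyl), C (pyran); lower unit D (benzo ring), E (trihydroxyphenyl), F (pyran). "Gc" = (2R,3S)-3,5,7-tris(benzyloxy)-2-[3,4,5-tris(benzyloxy)phenyl]chroman-8-yl.

**Route**

Step 1
Reactants: 1 (+)-gallocatechin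
Product: 2 5,7,3',4',5'-penta-O-benzyl-(+)-gallocatechin
Conditions: BnBr (5.5 equiv), K2CO3, DMF, 0 °C → rt, N2
Reagents that add atoms: benzyl bromide, BrCc1ccccc1
Why: Williamson etherification: under K2CO3 only the five phenols (not the C3 alcohol) are deprotonated and benzylated, and quick capping of the 4'-phenol should forestall quinone-methide epimerisation at C2 of ring F.

Step 2
Reactants: 2 5,7,3',4',5'-penta-O-benzyl-(+)-gallocatechin
Product: 3 3,5,7,3',4',5'-hexa-O-benzyl-(+)-gallocatechin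
Conditions: NaH, BnBr, n-Bu4NI (cat.), DMF, 0 °C → rt
Reagents that add atoms: benzyl bromide, BrCc1ccccc1
Why: Williamson etherification of the C3 alkoxide; with every phenol already capped there is no base-induced ring opening at C2, so both stereocentres are kept.

Step 3
Reactants: 3 3,5,7,3',4',5'-hexa-O-benzyl-(+)-gallocatechin
Product: 4 8-bromo-3,5,7,3',4',5'-hexa-O-benzyl-(+)-gallocatechin (Gc–Br)
Conditions: NBS (1.0 equiv), CH2Cl2, −78 → 0 °C
Reagents that add atoms: N-bromosuccinimide, O=C1CCC(=O)N1Br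
Why: Electrophilic aromatic bromination: C8 of the 5,7-dialkoxylated ring D is the most reactive arene position, as in benzylated catechins, so one equivalent of NBS at low temperature should brominate there and not at C6 or on ring E.

Step 4
Reactants: 5 4-(benzyloxy)-2-hydroxybenzaldehyde
Product: 6 5-(benzyloxy)-2-formylphenyl tert-butyl carbonate
Conditions: Boc2O, DMAP (cat.), i-Pr2NEt (cat.), THF, rt
Reagents that add atoms: di-tert-butyl dicarbonate, CC(C)(C)OC(=O)OC(=O)OC(C)(C)C
Why: DMAP-catalysed O-acylation of the phenol gives the aryl carbonate that later triggers quinone methide release; the aldehyde is untouched.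

Step 5
Reactants: 7 (1S,2R)-(+)-trans-2-phenylcyclohexan-1-ol; 8 vinyl acetate
Product: 9 (1S,2R)-2-phenylcyclohexyl vinyl ether
Conditions: [Ir(cod)Cl]2 (1 mol%), Na2CO3 (0.6 equiv), toluene, 100 °C
Reagents that add atoms: none
Why: Iridium-catalysed transfer vinylation (alcohol addition to the coordinated vinyl ester, then β-acetate elimination) forms the O–vinyl bond without touching the carbinol C–O bond, so the (1S,2R) configuration is kept.

Step 6
Reactants: 4 8-bromo-3,5,7,3',4',5'-hexa-O-benzyl-(+)-gallocatechin; 6 5-(benzyloxy)-2-formylphenyl tert-butyl carbonate; 9 (1S,2R)-2-phenylcyclohexyl vinyl ether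
Product: 14 (2R,4R)-7-(benzyloxy)-4-Gc-2-{[(1S,2R)-2-phenylcyclohexyl]oxy}chroman (2,4-cis acetal), via aryllithium 10 (not isolated), via lithium alkoxide 11 (not isolated), via lithium phenoxide carbonate 12 (not isolated), via ortho-quinone methide 13 (not isolated)
Conditions: 4, t-BuLi (2.0 equiv), THF/Et2O, −78 °C; then 6, −78 °C; then MgBr2·OEt2, 9 (3 equiv), −78 °C → rt
Reagents that add atoms: none
Why: Bromine–lithium exchange on 4 gives aryllithium 10, which adds to the formyl group of 6; in alkoxide 11 the Boc group migrates from the phenolic to the benzylic oxygen (12), and magnesium-assisted β-elimination of tert-butyl carbonate releases the (E)-ortho-quinone methide 13 (O1=C8a–C4a=C4 of ring A, C4 carrying C8 of ring D), which is captured at once by enol ether 9 in an inverse-electron-demand hetero-Diels–Alder reaction. The closest known reaction type is the three-component benzopyran synthesis from O-Boc salicylaldehydes, organometallic reagents and vinyl ethers, including its auxiliary-controlled variant with 2-phenylcyclohexyl vinyl ethers. Ring C is closed by an intermolecular [4+2] cycloaddition (4π oxa-diene + 2π enol ether) that forms C3–C4 and O1–C2 in one asynchronous event, the nucleophilic CH2 terminus of 9 bonding to the methide carbon so that the alkoxy group ends up at C2. C4 is set by the auxiliary: in the s-trans enol ether the phenyl group is expected to shield the Si face of the oxygen-bearing vinyl carbon, so its Re face meets the E-methide in an endo transition state, which should give the (4R) configuration and a 2,4-cis acetal; C2 (2R) is a placeholder that step 7 rewrites. The step needs regiocontrol of the interflavan bond (secured by the C8 bromine of 4), face control at C4 (secured by the auxiliary and not by the remote centres of ring F) and chemoselectivity against quinone methide dimerisation (secured by its slow release at low temperature in the presence of excess 9).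

Step 7
Reactants: 14 (2R,4R)-7-(benzyloxy)-4-Gc-2-{[(1S,2R)-2-phenylcyclohexyl]oxy}chroman; 15 potassium [4-(benzyloxy)phenyl]trifluoroborate
Product: 16 (2S,4R)-7-(benzyloxy)-2-[4-(benzyloxy)phenyl]-4-Gc-chroman (octa-O-benzyl target)
Conditions: 15 (3 equiv), BF3·OEt2 (4 equiv), CH2Cl2/MeCN, −40 → 0 °C
Reagents that add atoms: none
Why: Oxocarbenium C-arylation of a cyclic O,O-acetal with an organotrifluoroborate: BF3 ionises the exocyclic alkyl–oxygen bond of 14 to the ring-C oxocarbenium ion, and the aryl group of the ArBF2 formed in the flask adds to C2 anti to the di-ortho-substituted C4 aryl group (1,3-induction), which should give the 2,4-trans (2S,4R) flavan and release the auxiliary.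

Step 8
Reactants: 16 (2S,4R)-7-(benzyloxy)-2-[4-(benzyloxy)phenyl]-4-Gc-chroman
Product: 17 (2S,4R)-4',7-dihydroxyflavan-(4→8)-(+)-gallocatechin (CNP0220331.3)
Conditions: H2 (1 atm), Pd(OH)2/C, THF/MeOH/H2O, rt
Reagents that add atoms: none
Why: Hydrogenolysis of the eight benzyl ethers over Pd(OH)2/C; the cyclic benzylic C2–O1 bonds and the C4–C8 bond survive such conditions in benzylated proanthocyanidins, and no stereocentre is touched.

**Compound list**

1 | (+)-gallocatechin, (2R,3S)-2-(3,4,5-trihydroxyphenyl)chroman-3,5,7-triol | c1c(O)cc(O)c2c1O[C@H](c1cc(O)c(O)c(O)c1)[C@@H](O)C2 | starting material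
2 | 5,7,3',4',5'-penta-O-benzyl-(+)-gallocatechin | c1c(OCc3ccccc3)cc(OCc3ccccc3)c2c1O[C@H](c1cc(OCc3ccccc3)c(OCc3ccccc3)c(OCc3ccccc3)c1)[C@@H](O)C2 | intermediate
3 | 3,5,7,3',4',5'-hexa-O-benzyl-(+)-gallocatechin | c1c(OCc3ccccc3)cc(OCc3ccccc3)c2c1O[C@H](c1cc(OCc3ccccc3)c(OCc3ccccc3)c(OCc3ccccc3)c1)[C@@H](OCc1ccccc1)C2 | intermediate
4 | 8-bromo-3,5,7,3',4',5'-hexa-O-benzyl-(+)-gallocatechin | Brc1c(OCc3ccccc3)cc(OCc3ccccc3)c2c1O[C@H](c1cc(OCc3ccccc3)c(OCc3ccccc3)c(OCc3ccccc3)c1)[C@@H](OCc1ccccc1)C2 | intermediate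
5 | 4-(benzyloxy)-2-hydroxybenzaldehyde | O=Cc1ccc(OCc2ccccc2)cc1O | starting material
6 | 5-(benzyloxy)-2-formylphenyl tert-butyl carbonate | O=Cc1ccc(OCc2ccccc2)cc1OC(=O)OC(C)(C)C | intermediate
7 | (1S,2R)-(+)-trans-2-phenylcyclohexan-1-ol | O[C@H]1CCCC[C@@H]1c1ccccc1 | starting material
8 | vinyl acetate | C=COC(C)=O | starting material
9 | (1S,2R)-2-phenylcyclohexyl vinyl ether | C=CO[C@H]1CCCC[C@@H]1c1ccccc1 | intermediate
10 | 8-lithio-hexa-O-benzyl-(+)-gallocatechin (Gc–Li) | [Li]c1c(OCc3ccccc3)cc(OCc3ccccc3)c2c1O[C@H](c1cc(OCc3ccccc3)c(OCc3ccccc3)c(OCc3ccccc3)c1)[C@@H](OCc1ccccc1)C2 | intermediate (not isolated)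
11 | lithium alkoxide of Gc–CH(OH)–[4-(benzyloxy)-2-(Boc-oxy)phenyl], carbinol epimers | [Li+].[O-]C(c1c(OCc3ccccc3)cc(OCc3ccccc3)c2c1O[C@H](c1cc(OCc3ccccc3)c(OCc3ccccc3)c(OCc3ccccc3)c1)[C@@H](OCc1ccccc1)C2)c1ccc(OCc2ccccc2)cc1OC(=O)OC(C)(C)C | intermediate (not isolated)
12 | lithium 5-(benzyloxy)-2-[Gc–CH(OBoc)]phenoxide (Boc-migrated), epimers | [Li+].[O-]c1cc(OCc2ccccc2)ccc1C(OC(=O)OC(C)(C)C)c1c(OCc3ccccc3)cc(OCc3ccccc3)c2c1O[C@H](c1cc(OCc3ccccc3)c(OCc3ccccc3)c(OCc3ccccc3)c1)[C@@H](OCc1ccccc1)C2 | intermediate (not isolated)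
13 | (E)-3-(benzyloxy)-6-(Gc-methylidene)cyclohexa-2,4-dien-1-one (ortho-quinone methide) | O=C1C=C(OCc2ccccc2)C=C/C1=C\c1c(OCc3ccccc3)cc(OCc3ccccc3)c2c1O[C@H](c1cc(OCc3ccccc3)c(OCc3ccccc3)c(OCc3ccccc3)c1)[C@@H](OCc1ccccc1)C2 | intermediate (not isolated)
14 | (2R,4R)-7-(benzyloxy)-4-Gc-2-{[(1S,2R)-2-phenylcyclohexyl]oxy}chroman, 2,4-cis | O([C@H]1CCCC[C@@H]1c1ccccc1)[C@H]1C[C@@H](c2c(OCc4ccccc4)cc(OCc4ccccc4)c3c2O[C@H](c2cc(OCc4ccccc4)c(OCc4ccccc4)c(OCc4ccccc4)c2)[C@@H](OCc2ccccc2)C3)c2ccc(OCc3ccccc3)cc2O1 | intermediate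
15 | potassium [4-(benzyloxy)phenyl]trifluoroborate | [K+].F[B-](F)(F)c1ccc(OCc2ccccc2)cc1 | starting material
16 | (2S,4R)-7-(benzyloxy)-2-[4-(benzyloxy)phenyl]-4-Gc-chroman, 2,4-trans | c1ccccc1COc1ccc([C@@H]2C[C@@H](c3c(OCc5ccccc5)cc(OCc5ccccc5)c4c3O[C@H](c3cc(OCc5ccccc5)c(OCc5ccccc5)c(OCc5ccccc5)c3)[C@@H](OCc3ccccc3)C4)c3ccc(OCc4ccccc4)cc3O2)cc1 | intermediate
17 | (2S,4R)-4',7-dihydroxyflavan-(4→8)-(+)-gallocatechin, CNP0220331.3 | Oc1ccc([C@@H]2C[C@@H](c3c(O)cc(O)c4c3O[C@H](c3cc(O)c(O)c(O)c3)[C@@H](O)C4)c3ccc(O)cc3O2)cc1 | target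

**Totals**

Total step count: 8. Longest linear sequence: 6 steps (1, 2, 3, 6, 7, 8).

**Steps most likely to fail**

Step 7. The aryl group may be delivered without face control, for instance inside the ion pair on the side the alkoxy group left. Ring C may open by endocyclic C–O cleavage. The oxocarbenium ion may be intercepted by the neighbouring C7 benzyloxy oxygen of ring D, or may lose a proton to the 4H-chromene before the slow aryl transfer. The fallback sets out from 14 and comes back at 16. Acid hydrolysis of the acetal (aqueous HCl, THF) should give the lactol F1 and return the auxiliary. Excess [4-(benzyloxy)phenyl]magnesium bromide in THF should add to the ring-opened hydroxy-aldehyde tautomer to give the diol F2 as carbinol epimers. MnO2 should oxidise the benzylic alcohol to the ketone F3. Corey–Bakshi–Shibata reduction with (S)-Me-CBS and BH3·SMe2 should give the (R)-carbinol F4 under reagent control. A Mitsunobu cyclisation (PPh3, DIAD, THF, 0 °C) should then close ring C with inversion at C2 to give the 2,4-trans flavan 16.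

Step 6. The hindered, donor-stabilised quinone methide may react sluggishly or with poor facial selectivity. It may dimerise, or the aryllithium may attack the carbonate instead of the aldehyde. The fallback sets out from 3 and comes back at 16. Claisen–Schmidt condensation of 1-[4-(benzyloxy)-2-hydroxyphenyl]ethanone with 4-(benzyloxy)benzaldehyde (KOH, EtOH) should give the chalcone F5. Oxa-Michael cyclisation (NaOAc, EtOH, reflux) should give the racemic flavanone F6. Kinetic resolution by asymmetric transfer hydrogenation (RuCl[(S,S)-TsDPEN](p-cymene), HCO2H/Et3N) should reduce the (2S) enantiomer to the (2S,4S)-flavan-4-ol F7. TMSOTf-mediated Friedel–Crafts coupling of F7 with excess 3 (CH2Cl2, −78 °C) should ionise C4 and bond it to C8 of ring D, by axial attack anti to the C2 aryl group, to give 16.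

Step 8. Removal of eight benzyl groups may stall at partly protected stages. The benzylic ring C–O bonds may be over-reduced, or the pyrogallol ring may oxidise in air on work-up. The fallback sets out from 16 and ends at 17. It is a non-reductive Lewis-acid debenzylation with a cation scavenger (BCl3, pentamethylbenzene, CH2Cl2, −78 °C), which transfers the benzyl cations to the arene; it makes no new compound on the way.

**Further compounds**

F1 | step 7 | (4R)-7-(benzyloxy)-4-Gc-chroman-2-ol (lactol, anomers) | OC1C[C@@H](c2c(OCc4ccccc4)cc(OCc4ccccc4)c3c2O[C@H](c2cc(OCc4ccccc4)c(OCc4ccccc4)c(OCc4ccccc4)c2)[C@@H](OCc2ccccc2)C3)c2ccc(OCc3ccccc3)cc2O1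
F2 | step 7 | (3R)-1-[4-(benzyloxy)phenyl]-3-[4-(benzyloxy)-2-hydroxyphenyl]-3-Gc-propan-1-ol (C1 epimers) | OC(c1ccc(OCc2ccccc2)cc1)C[C@@H](c1c(OCc3ccccc3)cc(OCc3ccccc3)c2c1O[C@H](c1cc(OCc3ccccc3)c(OCc3ccccc3)c(OCc3ccccc3)c1)[C@@H](OCc1ccccc1)C2)c1ccc(OCc2ccccc2)cc1O
F3 | step 7 | (3R)-1-[4-(benzyloxy)phenyl]-3-[4-(benzyloxy)-2-hydroxyphenyl]-3-Gc-propan-1-one | O=C(c1ccc(OCc2ccccc2)cc1)C[C@@H](c1c(OCc3ccccc3)cc(OCc3ccccc3)c2c1O[C@H](c1cc(OCc3ccccc3)c(OCc3ccccc3)c(OCc3ccccc3)c1)[C@@H](OCc1ccccc1)C2)c1ccc(OCc2ccccc2)cc1O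
F4 | step 7 | (1R,3R)-1-[4-(benzyloxy)phenyl]-3-[4-(benzyloxy)-2-hydroxyphenyl]-3-Gc-propan-1-ol | O[C@@H](c1ccc(OCc2ccccc2)cc1)C[C@@H](c1c(OCc3ccccc3)cc(OCc3ccccc3)c2c1O[C@H](c1cc(OCc3ccccc3)c(OCc3ccccc3)c(OCc3ccccc3)c1)[C@@H](OCc1ccccc1)C2)c1ccc(OCc2ccccc2)cc1O
F5 | step 6 | (E)-1-[4-(benzyloxy)-2-hydroxyphenyl]-3-[4-(benzyloxy)phenyl]prop-2-en-1-one | O=C(/C=C/c1ccc(OCc2ccccc2)cc1)c1ccc(OCc2ccccc2)cc1O
F6 | step 6 | racemic 7-(benzyloxy)-2-[4-(benzyloxy)phenyl]chroman-4-one | O=C1CC(c2ccc(OCc3ccccc3)cc2)Oc2cc(OCc3ccccc3)ccc12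
F7 | step 6 | (2S,4S)-7-(benzyloxy)-2-[4-(benzyloxy)phenyl]chroman-4-ol (2,4-cis) | c1ccccc1COc1ccc([C@@H]2C[C@H](O)c3ccc(OCc4ccccc4)cc3O2)cc1
F0 | step 8 | none | none
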